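The pyranone ring is opened at O1–C2 and its carbonyl carbon is excised. C4 lies between C4a of the benzene ring, whose neighbours C5 and C8a both carry oxygen and are interchangeable before ring closure, and the C3–C2 unit that bears the tricosyl chain. C4 is therefore introduced as carbon monoxide gas and C3–C2 as the two sp carbons of a 1-alkyne. One palladium-catalysed carbonylative Sonogashira coupling unites the mirror-symmetric 1-iodo-2,4,6-trimethoxy-3,5-dimethylbenzene, CO and pentacos-1-yne, forging C4a–C4 and C4–C3 and delivering the whole carbon skeleton as an aryl ynone. Diethylamine addition and demethylative ring closure then complete the chromone.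

Key step: step 5

Remark: atom labels such as C4a follow the chromone numbering of the target; 2,4,6-trimethoxytoluene is taken as a catalogue compound, and the methyl ethers are kept because they direct the lithiation and keep the iodide symmetric.
Remark: enaminone 12 is drawn as the E isomer expected for a tertiary vinylogous amide; its geometry is erased in the ring closure.

Step 1
Reactants: 1 2,4,6-trimethoxytoluene
Product: 3 1,3,5-trimethoxy-2,4-dimethylbenzene, via aryllithium 2 (not isolated)
Conditions: n-BuLi, TMEDA, THF, 0 °C; then MeI, 0 °C to rt
Reagents that add atoms: iodomethane, CI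
Why: Directed ortho-lithiation at a ring C–H flanked by two methoxy groups (the two open positions are equivalent), followed by SN2 methylation of the aryllithium, should install the second methyl group cleanly.

Step 2
Reactants: 3 1,3,5-trimethoxy-2,4-dimethylbenzene
Product: 4 1-iodo-2,4,6-trimethoxy-3,5-dimethylbenzene
Conditions: NIS, TFA (cat.), MeCN, rt, dark
Reagents that add atoms: N-iodosuccinimide, O=C1CCC(=O)N1I
Why: Electrophilic aromatic iodination of a strongly activated arene with a single open ring position, so no regiochemistry has to be controlled.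

Step 3
Reactants: 5 1-(trimethylsilyl)propyne; 6 1-bromodocosane
Product: 8 trimethyl(pentacos-1-yn-1-yl)silane, via propargyllithium 7 (not isolated)
Conditions: n-BuLi, THF, −78 to −20 °C; then 6, DMPU, THF, −20 °C to rt
Reagents that add atoms: none
Why: Propargylic deprotonation of the silylpropyne and SN2 alkylation by the primary bromide, the bulky silyl group steering attack through the CH2 terminus so that the alkyne and not the allene should dominate.

Step 4
Reactants: 8 trimethyl(pentacos-1-yn-1-yl)silane
Product: 9 pentacos-1-yne
Conditions: K2CO3 (0.2 equiv), MeOH/THF, rt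
Reagents that add atoms: none
Why: Base-mediated protodesilylation of an alkynylsilane (methoxide attacks silicon, methanol protonates the acetylide), with THF keeping the waxy substrate in solution.

Step 5
Reactants: 4 1-iodo-2,4,6-trimethoxy-3,5-dimethylbenzene; 9 pentacos-1-yne; 10 carbon monoxide
Product: 11 1-(2,4,6-trimethoxy-3,5-dimethylphenyl)hexacos-2-yn-1-one
Conditions: PdCl2(PPh3)2 (5 mol %), CuI (2 mol %), Et3N, THF, CO 10 bar, 60 °C, slow addition of 9
Reagents that add atoms: none
Why: Zerovalent palladium, formed in the flask from the divalent palladium precatalyst PdCl2(PPh3)2, adds oxidatively to the C–I bond of 4, CO inserts into the aryl–palladium bond, the copper acetylide generated from 9, CuI and Et3N transfers its alkynyl group to the aroyl palladium centre, and reductive elimination releases the ynone with the new C4a–C4 and C4–C3 bonds. The closest known reaction type is the carbonylative Sonogashira coupling of aryl iodides with terminal alkynes to give alkynones. No ring is closed and no stereocentre is created. The selectivity needed is CO insertion ahead of alkynyl transfer, which would otherwise give the direct aryl–alkyne coupling product; the two ortho methoxy groups crowd the aryl palladium centre and slow transmetalation there, whereas insertion of the small CO relieves that crowding, and CO pressure, a low CuI loading and slow addition of 9 act in the same sense. Because 4 has a mirror plane through the C–I bond, no regiochemical choice arises and either ortho oxygen can later become O1.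

Step 6
Reactants: 11 1-(2,4,6-trimethoxy-3,5-dimethylphenyl)hexacos-2-yn-1-one
Product: 12 (E)-3-(diethylamino)-1-(2,4,6-trimethoxy-3,5-dimethylphenyl)hexacos-2-en-1-one
Conditions: Et2NH (5 equiv), THF/EtOH, 40 °C
Reagents that add atoms: diethylamine, CCNCC
Why: Aza-Michael addition of a secondary amine to the ynone should give the vinylogous amide, which leaves C2 as the only electrophilic site for the later phenol attack, so that the six-membered pyranone and not a five-membered aurone must form.

Step 7
Reactants: 12 (E)-3-(diethylamino)-1-(2,4,6-trimethoxy-3,5-dimethylphenyl)hexacos-2-en-1-one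
Product: 14 5,7-dihydroxy-6,8-dimethyl-2-tricosyl-4H-chromen-4-one (target), via triphenol enaminone 13 (not isolated)
Conditions: BBr3 (8 equiv), CH2Cl2, −78 °C to rt; then H2O, aq. HCl, THF, 50 °C
Reagents that add atoms: none
Why: Lewis-acid cleavage of the three aryl methyl ethers (bromide attacks the methyl group of each boron-complexed ether) is followed by acid-promoted addition–elimination, in which an ortho hydroxyl attacks C2 of the protonated vinylogous amide and diethylamine departs; both ortho hydroxyls are equivalent, so a single chromone should result.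

Compound list
1 | 2,4,6-trimethoxytoluene | Cc1c(OC)cc(OC)cc1OC | starting material
2 | (2,4,6-trimethoxy-3-methylphenyl)lithium | [Li]c1c(OC)cc(OC)c(C)c1OC | intermediate
3 | 1,3,5-trimethoxy-2,4-dimethylbenzene | COc1cc(OC)c(C)c(OC)c1C | intermediate
4 | 1-iodo-2,4,6-trimethoxy-3,5-dimethylbenzene | COc1c(C)c(OC)c(C)c(OC)c1I | intermediate
5 | 1-(trimethylsilyl)propyne | CC#C[Si](C)(C)C | starting material
6 | 1-bromodocosane | CCCCCCCCCCCCCCCCCCCCCCBr | starting material
7 | (3-(trimethylsilyl)prop-2-yn-1-yl)lithium | [Li]CC#C[Si](C)(C)C | intermediate
8 | trimethyl(pentacos-1-yn-1-yl)silane | CCCCCCCCCCCCCCCCCCCCCCCC#C[Si](C)(C)C | intermediate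
9 | pentacos-1-yne | CCCCCCCCCCCCCCCCCCCCCCCC#C | intermediate
10 | carbon monoxide | [C-]#[O+] | starting material
11 | 1-(2,4,6-trimethoxy-3,5-dimethylphenyl)hexacos-2-yn-1-one | CCCCCCCCCCCCCCCCCCCCCCCC#CC(=O)c1c(OC)c(C)c(OC)c(C)c1OC | intermediate
12 | (E)-3-(diethylamino)-1-(2,4,6-trimethoxy-3,5-dimethylphenyl)hexacos-2-en-1-one | CCCCCCCCCCCCCCCCCCCCCCC/C(N(CC)CC)=C\C(=O)c1c(OC)c(C)c(OC)c(C)c1OC | intermediate
13 | (E)-3-(diethylamino)-1-(2,4,6-trihydroxy-3,5-dimethylphenyl)hexacos-2-en-1-one | CCCCCCCCCCCCCCCCCCCCCCC/C(N(CC)CC)=C\C(=O)c1c(O)c(C)c(O)c(C)c1O | intermediate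
14 | 5,7-dihydroxy-6,8-dimethyl-2-tricosyl-4H-chromen-4-one (CNP0267428.0) | CCCCCCCCCCCCCCCCCCCCCCCc1cc(=O)c2c(O)c(C)c(O)c(C)c2o1 | target

Total step count: 7.
Longest linear sequence: 5 steps (steps 1, 2, 5, 6, 7 from compound 1; equally steps 3, 4, 5, 6, 7 from compounds 5 and 6).

Steps most likely to fail

1. Step 5. The alkynyl group may be transferred to the aryl palladium centre before CO has inserted, giving direct coupling. Oxidative addition at the crowded, electron-rich C–I bond may also stall under CO, or the alkyne may dimerise oxidatively on copper. The fallback takes C4 from a formyl group instead of CO; it sets out from 3 and 9 and comes back at 11. Compound 3 would be lithiated at its last ring position (n-BuLi, TMEDA, THF, 0 °C) to (2,4,6-trimethoxy-3,5-dimethylphenyl)lithium F1. Quenching with DMF and aqueous NH4Cl work-up should give 2,4,6-trimethoxy-3,5-dimethylbenzaldehyde F2. Alkyne 9 would be deprotonated with n-BuLi in THF to lithium pentacos-1-yn-1-ide F3, which should add to F2 to give racemic 1-(2,4,6-trimethoxy-3,5-dimethylphenyl)hexacos-2-yn-1-ol F4 after NH4Cl work-up. Oxidation of the propargylic benzylic alcohol with MnO2 in CH2Cl2 at rt should then deliver ynone 11.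

2. Step 7. Ether cleavage may stop short at the hindered C7 oxygen, or the vinylogous amide may be hydrolysed or degraded by the Lewis acid before the ring closes. The fallback separates ring closure from full deprotection; it sets out from 12 and comes back at 14. BCl3 in CH2Cl2 (−78 to 0 °C) should cleave only one carbonyl-chelated ortho ether, giving (E)-3-(diethylamino)-1-(2-hydroxy-4,6-dimethoxy-3,5-dimethylphenyl)hexacos-2-en-1-one F5. Warming with aqueous HCl in THF should close this to the robust 5,7-dimethoxy-6,8-dimethyl-2-tricosyl-4H-chromen-4-one F6. The remaining two ethers would then be cleaved with 48 % aq. HBr in AcOH at reflux, the classical demethylation of methoxychromones, to give 14.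

3. Step 3. The lithiated silylpropyne may react through its allenyl terminus, or substitution may be slow because the C22 bromide is poorly soluble at low temperature, leaving elimination to compete. The fallback reverses the polarity of the two partners; it sets out from 6 and comes back at 8. Bromide 6 would be converted with Mg in THF at reflux into docosylmagnesium bromide F7. This would be coupled with commercial 3-bromo-1-(trimethylsilyl)prop-1-yne under CuBr·SMe2 catalysis (THF, −30 °C to rt). The silyl group blocks attack at the remote alkyne carbon, so 8 should form by direct displacement.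

Further compounds
F1 | step 5 | (2,4,6-trimethoxy-3,5-dimethylphenyl)lithium | [Li]c1c(OC)c(C)c(OC)c(C)c1OC
F2 | step 5 | 2,4,6-trimethoxy-3,5-dimethylbenzaldehyde | O=Cc1c(OC)c(C)c(OC)c(C)c1OC
F3 | step 5 | lithium pentacos-1-yn-1-ide | CCCCCCCCCCCCCCCCCCCCCCCC#C[Li]
F4 | step 5 | racemic 1-(2,4,6-trimethoxy-3,5-dimethylphenyl)hexacos-2-yn-1-ol | CCCCCCCCCCCCCCCCCCCCCCCC#CC(O)c1c(OC)c(C)c(OC)c(C)c1OC
F5 | step 7 | (E)-3-(diethylamino)-1-(2-hydroxy-4,6-dimethoxy-3,5-dimethylphenyl)hexacos-2-en-1-one | CCCCCCCCCCCCCCCCCCCCCCC/C(N(CC)CC)=C\C(=O)c1c(O)c(C)c(OC)c(C)c1OC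
F6 | step 7 | 5,7-dimethoxy-6,8-dimethyl-2-tricosyl-4H-chromen-4-one | CCCCCCCCCCCCCCCCCCCCCCCc1cc(=O)c2c(OC)c(C)c(OC)c(C)c2o1
F7 | step 3 | docosylmagnesium bromide | CCCCCCCCCCCCCCCCCCCCCC[Mg]Br
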